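| setting | larch | ash | oak | cedar | birch |
|---|---|---|---|---|---|
| starting material | 120 mM | 120 mM | 60.0 mM | 120 mM | 60.0 mM |
| free catalyst | 1.20 mM | 3.60 mM | 1.20 mM | 1.20 mM | 0.400 mM |
| target |  |  |  | 36.0 mM |  |
| time |  |  |  |  | 89 h |

| run | time / h | [target] / mM |
|---|---|---|
| larch run | 4.0 | 12.7 |
| larch run | 12 | 21.2 |
| larch run | 23 | 26.5 |
| larch run | 36 | 28.1 |
| larch run | 52 | 29.6 |
| larch run | 70 | 30.2 |
| larch run | 89 | 29.8 |
| ash run | 4.0 | 31.9 |
| ash run | 12 | 49.0 |
| ash run | 23 | 56.9 |
| ash run | 36 | 60.2 |
| ash run | 52 | 62.0 |
| ash run | 70 | 63.9 |
| ash run | 89 | 63.7 |
| oak run | 4.0 | 4.7 |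
| oak run | 12 | 9.9 |
| oak run | 23 | 13.0 |
| oak run | 36 | 13.9 |
| oak run | 52 | 14.8 |
| oak run | 70 | 15.1 |
| oak run | 89 | 15.2 |
| cedar run | 4.0 | 48.8 |
| cedar run | 12 | 57.8 |
| cedar run | 23 | 62.4 |
| cedar run | 36 | 64.8 |
| cedar run | 52 | 64.9 |
| cedar run | 70 | 66.6 |
| cedar run | 89 | 66.3 |

(each reading ± 0.4 mM)

- Overall: starting material -> target, with free catalyst as catalyst.
- Constant volume, constant temperature.
- A reading of a species includes what of it is bound.
- An order is taken over about fifteen percent of the charge, up and down.

* reaction order in [free catalyst] at the outset, round the charge of the larch run, defined at two percent of the starting material turned into target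
* reaction order in [starting material] at the outset, round the charge of the larch run, defined at two percent of the starting material turned into target (one fixed amount of target, the same in the runs compared)
* target in the birch run at 89 h, as a share of the starting material charged

The easy step is one division at the last reading of a run, at 89 h: target made over the charge not turned into target.

larch: 0.330
oak: 0.339
cedar, seed subtracted: 0.338
ash: 1.13

This ratio is the plateau odds, a selectivity factor, as for two parallel drains on one tank. As read, it stays level when the charge of starting material is halved or target is seeded, so oak, with the same charge as birch, is the base for birch.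

Catalyst moves it. Ash has 3.00 times the catalyst of larch and 3.42 times the odds.

Birch has less catalyst than oak, so the oak share of 25.3% is a crude ceiling. Two tighter edges follow, if the larch-to-ash trend holds below larch. Odds per catalyst rise with catalyst, so plain proportion gives the upper edge, and the same steepness as ash over larch gives the lower:

upper: 0.113, share 10.2%
lower: 0.0991, share 9.01%

Between 52 h and 89 h, oak, with the birch charge of starting material, read 14.8 mM and then 15.2 mM. The bracket therefore sets birch against oak at the same time, 89 h, and claims no plateau for birch.

The forecast gives 0.95 in free catalyst, 1.6 in starting material, and 10% for birch, on the ground that “The catalyst is dying”. By another route its birch value lands inside the bracket.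

The flask gives 1.1, 1.7 and 10.2%, so the two part on the catalyst order. The birch odds are 0.114, at the upper edge.

    free catalyst + starting material ⇌ catalyst-substrate complex, settled at all times (5.270 M⁻¹)
    catalyst-substrate complex + starting material ⇌ doubly bound catalyst, settled at all times (0.9200 M⁻¹)
    doubly bound catalyst → target + catalyst-substrate complex (97.56 h⁻¹)
    free catalyst + starting material → spent catalyst + starting material (0.6300 M⁻¹ h⁻¹)
    2 starting material → homo dimer (0.3996 M⁻¹ h⁻¹)

In ash, doubly bound catalyst gave target while starting material also went to homo dimer and free catalyst to spent catalyst. The larch odds times the ash rate ratio of 3.2 at equal target make 1.05, a share of 51.2%, against a last ash reading of 53.1%, with a quarter of the charge reached at 3.61 h in ash and 66.4 h in larch.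

The runs are simulated for an exercise.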